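Which flask ends with the larger share of its L turned into Q, delta or alpha?

1. the winner by amount of Q, in percent of the L charged; "neither" if no more than 2 percentage points parts them (delta / alpha / neither)
2. how much Q is there at the end, in percent of the L charged: delta
3. how much Q is there at the end, in percent of the L charged: alpha

| flask | L | E | remark | time |
|---|---|---|---|---|
| summer | 0.053 M (fed, over 50 s) | 0.10 mM | run made earlier; the fed solution adds 0.25 times the starting volume |  |
| winter | 0.10 M (fed, over 50 s) | 0.10 mM | run made earlier; the fed solution adds 0.25 times the starting volume |  |
| dawn | 0.24 M (fed, over 50 s) | 0.10 mM | run made earlier; the fed solution adds 0.25 times the starting volume |  |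
| delta | 0.20 M (fed, over 50 s) | 0.10 mM | the fed solution adds 0.25 times the starting volume | 1.0 h |
| alpha | 0.060 M | 0.10 mM | everything together at the start, the whole solution of L included, so that from the start the volume is larger by 0.25 times the starting volume | 0.60 h |

| summer: time / min | summer: Q / % | winter: time / min | winter: Q / % | dawn: time / min | dawn: Q / % |
|---|---|---|---|---|---|
| 5.00 | 16.4 | 5.00 | 14.7 | 12.0 | 9.5 |
| 10.0 | 19.5 | 10.0 | 17.3 | 25.0 | 9.4 |
| 15.0 | 20.0 | 15.0 | 17.1 | 40.0 | 9.9 |
| 30.0 | 18.6 | 30.0 | 17.3 | 50.0 | 9.4 |
| 60.0 | 19.3 | 60.0 | 16.6 | 60.0 | 9.7 |

(readings scatter by 0.5 percentage points)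

- every charge counts on the volume at the start, and the solution that is fed holds the whole dose

I start from the balance of E, the reagent charged in the smaller amount: 0.10 mM against 0.060 M of L even in alpha. The readings stop rising by about 15.0 min with most of the L unconverted, so I ask what a charge of E delivers. The last 3 readings of each run give 102 Q per E in summer, 170 in winter and 232 in dawn. This number, the Q at the plateau per E charged, is the total turnover number, and it rises with the charge of L.

Delta has 60 min and alpha 36 min, which is longer than that plateau time, so I interpolate the number at each charge. Delta gets 214, which is 10.7% of its L, and alpha gets 112, which is 18.7%.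

Now I turn the question round. For alpha to stand within 2 percentage points of delta, with delta held at my figure, alpha's number would have to fall to 76.3, which is lower than the summer number and a loss of about a third of my figure. Alpha goes in at once while the runs were fed, so its figure is the less sure, but I still commit to alpha.

The forecast also names alpha, with 11.8% for delta, higher than my figure, and 18.8% for alpha, noting that "Both flasks run well past the plateau time".

The flask gives alpha: 11.2% in delta and 22.1% in alpha.

    L + E → Q + E, rate k1*[L]*[E]/(1 + ([L]/Km1) + ([L]/Ksi1)^2) (0.430 M, 0.160 M, k = 1600 /M/min)
    E → J (k = 0.420 /min)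
    2 E → X (k = 240 /M/min)

In delta, the half-life of E by the path to J is 1.7 min, far shorter than the 60 min allowed, and half of the turnover to Q is done by 1.81 min. At 0.500 h delta holds E at 0%, J at 95.4% and X at 4.58% of the E charged. The turnover number comes to 223 in delta, and in alpha to 132, more than my 112. For a flask like delta with 0.12 M of L, the number interpolated from winter and dawn, 179, gives 14.9% of its L as Q, and that flask ends with Q at 15.6% of its L.

(The data are calculated for substances that don't exist; noise was put on by code.)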